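**Retrosynthetic overview**
1. Feature: ring A of the flavone (C-4a, C-5, C-6, C-7, C-8, C-8a, flavone numbering) is a 5,7-dioxygenated benzene ring fused to the 4-pyranone ring C, with the terpenoid CH2 on C-6 between O-5 and O-7. C-5 with its OH, C-6 and C-7 with its oxygen can therefore come from a ketene carbonyl and a siloxyalkyne.
2. Key disconnection (ring A, made last): C-8–C-8a (Wolff shift), C-5–C-6 and C-7–C-8 ([2+2]), C-4a–C-5 (6π closure). This leads back to pyranonyl diazo ketone 23 and siloxyalkyne 12; one global desilylation then gives the target.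
3. Alkyne 12: the cyclohexane ring is bought as enone 1. CBS reduction sets the carbinol, a Johnson–Claisen rearrangement sets the second ring stereocentre trans to it and creates the exocyclic methylene, and a Kowalski homologation turns the ester into the ynol silyl ether.
4. Diazo ketone 23: ring B is bought as 3,4-dihydroxyacetophenone. Two Claisen condensations (ethyl acetate, diethyl oxalate) and acid cyclodehydration build ring C as the 4-pyranone-2-carboxylic acid, which is silylated and converted into the diazomethyl ketone.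
5. Order of ring formation: cyclohexane ring and ring B (from the starting materials), ring C (step 10), ring A (step 13).

Key step: step 13

Remark: flavone numbering is used for ring A and ring C atoms; diazomethane is taken as freshly prepared from commercial N-methyl-N-nitroso-p-toluenesulfonamide; the catechol is carried as MOM ethers through the base- and acid-mediated pyranone construction and as TBS ethers only afterwards, because aryl silyl ethers would not survive those conditions.

**Route**

Step 1
Reactants: 1 4,4-dimethylcyclohex-2-en-1-one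
Product: 2 2-iodo-4,4-dimethylcyclohex-2-en-1-one
Conditions: I2, pyridine, CH2Cl2, 0 °C to rt
Reagents that add atoms: iodine, II
Why: α-Iodination of an enone by pyridine conjugate addition, iodination of the enolate and elimination (Baylis–Hillman-type α-halogenation) should place iodine on C-2, the only vinylic α-position.

Step 2
Reactants: 2 2-iodo-4,4-dimethylcyclohex-2-en-1-one
Product: 3 (1S)-2-iodo-4,4-dimethylcyclohex-2-en-1-ol
Conditions: (R)-Me-CBS oxazaborolidine [(R)-1-methyl-3,3-diphenyltetrahydro-1H,3H-pyrrolo[1,2-c][1,3,2]oxazaborole] (cat.), BH3·SMe2, THF, −20 °C; aqueous work-up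
Reagents that add atoms: none
Why: CBS reduction in which the iodovinyl arm acts as the large and the ring CH2 as the small carbonyl substituent, so that the (R)-catalyst should deliver hydride to the face that gives the (S)-carbinol, the future C–OH stereocentre of the target.

Step 3
Reactants: 3 (1S)-2-iodo-4,4-dimethylcyclohex-2-en-1-ol
Product: 4 tert-butyl{[(1S)-2-iodo-4,4-dimethylcyclohex-2-en-1-yl]oxy}dimethylsilane
Conditions: t-BuMe2SiCl, imidazole, DMAP (cat.), DMF, rt
Reagents that add atoms: tert-butyldimethylsilyl chloride, CC(C)(C)[Si](C)(C)Cl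
Why: Standard silylation of a secondary alcohol gives an ether that survives organolithium, orthoester and ynolate chemistry and that also serves as the steric control element of step 5, the stereocentre being untouched.

Step 4
Reactants: 4 tert-butyl{[(1S)-2-iodo-4,4-dimethylcyclohex-2-en-1-yl]oxy}dimethylsilane
Product: 6 [(6S)-6-(tert-butyldimethylsilyloxy)-3,3-dimethylcyclohex-1-en-1-yl]methanol, via vinyllithium 5 (not isolated)
Conditions: t-BuLi (2.1 equiv), Et2O, −78 °C; (CH2O)n, −78 °C to 0 °C; aq NH4Cl at 0 °C
Reagents that add atoms: formaldehyde (from paraformaldehyde), C=O; tert-butyllithium (lithium of intermediate 5 only), [Li]C(C)(C)C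
Why: Iodine–lithium exchange gives vinyllithium 5, which adds to formaldehyde (1,2-addition of an organolithium to an aldehyde) to give the primary allylic alcohol, and the cold quench keeps the secondary silyl ether from migrating to the new alkoxide, the carbinol stereocentre not being involved.

Step 5
Reactants: 6 [(6S)-6-(tert-butyldimethylsilyloxy)-3,3-dimethylcyclohex-1-en-1-yl]methanol; 7 triethyl orthoacetate
Product: 9 ethyl 2-[(1S,3S)-3-(tert-butyldimethylsilyloxy)-6,6-dimethyl-2-methylidenecyclohexyl]acetate (ring substituents trans), via mixed ketene acetal 8 (not isolated)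
Conditions: MeC(OEt)3 (excess), EtCO2H (cat.), xylene, 140 °C, EtOH distilled off
Reagents that add atoms: none
Why: Johnson–Claisen rearrangement: acid-catalysed exchange gives ketene acetal 8, whose [3,3] shift forms the C–C bond at the ring carbon next to the gem-dimethyl group and moves the double bond into the exocyclic position, and the new stereocentre should be set trans to the silyloxy group because delivery to the face syn to OTBS would place the forming bond 1,3-diaxial to it in the chair-like transition state, so the (1S,3S) ester is expected.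

Step 6
Reactants: 9 ethyl 2-[(1S,3S)-3-(tert-butyldimethylsilyloxy)-6,6-dimethyl-2-methylidenecyclohexyl]acetate
Product: 12 tert-butyl{[(1S,3S)-4,4-dimethyl-2-methylidene-3-{3-[tri(propan-2-yl)silyloxy]prop-2-yn-1-yl}cyclohexyl]oxy}dimethylsilane, via dibromo enolate 10 (not isolated), via lithium ynolate 11 (not isolated)
Conditions: CH2Br2, lithium 2,2,6,6-tetramethylpiperidide, THF, −78 °C; 9; n-BuLi, −78 °C to rt; i-Pr3SiCl, −78 °C to rt
Reagents that add atoms: dibromomethane, BrCBr; chlorotri(propan-2-yl)silane, CC(C)[Si](Cl)(C(C)C)C(C)C; n-butyllithium (lithium of intermediates 10 and 11 only), [Li]CCCC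
Why: Kowalski ester homologation: LiCHBr2 adds to the ester, the dibromo ketone enolate 10 undergoes bromine–lithium exchange and 1,2-shift of the alkyl group (carbenoid rearrangement) to ynolate 11, in which the former ester carbon carries the oxygen and the dibromomethane carbon has been inserted next to the CH2 group, and the bulky silyl chloride traps 11 on oxygen, neither stereocentre being touched.

Step 7
Reactants: 13 3,4-dihydroxyacetophenone
Product: 14 1-[3,4-bis(methoxymethoxy)phenyl]ethan-1-one
Conditions: MeOCH2Cl, i-Pr2NEt, CH2Cl2, 0 °C to rt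
Reagents that add atoms: chloromethyl methyl ether, COCCl
Why: O-Alkylation of both phenols (methoxymethyl ether formation) gives acetals that survive the two base-mediated condensations and are shed by the acid of step 10.

Step 8
Reactants: 14 1-[3,4-bis(methoxymethoxy)phenyl]ethan-1-one; 15 ethyl acetate
Product: 16 1-[3,4-bis(methoxymethoxy)phenyl]butane-1,3-dione
Conditions: NaH, EtOAc, THF, reflux; AcOH
Reagents that add atoms: none
Why: Crossed Claisen condensation of the acetophenone sodium enolate with ethyl acetate, driven by deprotonation of the 1,3-diketone formed, supplies the two carbons that become C-4 and C-4a.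

Step 9
Reactants: 16 1-[3,4-bis(methoxymethoxy)phenyl]butane-1,3-dione; 17 diethyl oxalate
Product: 18 ethyl 6-[3,4-bis(methoxymethoxy)phenyl]-2,4,6-trioxohexanoate
Conditions: (CO2Et)2, NaOEt, EtOH, 0 °C to rt; AcOH
Reagents that add atoms: none
Why: Claisen condensation with diethyl oxalate under equilibrating ethoxide conditions should acylate the terminal methyl group, since only that product forms a stabilised bis-enolate and acylation at the central carbon is reversible.

Step 10
Reactants: 18 ethyl 6-[3,4-bis(methoxymethoxy)phenyl]-2,4,6-trioxohexanoate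
Product: 20 6-(3,4-dihydroxyphenyl)-4-oxo-4H-pyran-2-carboxylic acid, via pyranone ethyl ester 19 (not isolated)
Conditions: conc. HCl, EtOH, reflux; then 6 M HCl, AcOH, 100 °C
Reagents that add atoms: water, O
Why: Acid-catalysed cyclodehydration of the 1,3,5-triketone closes ring C by attack of the aryl ketone enol oxygen on the C-2 ketone, the same acid cleaves both MOM acetals, and aqueous acid then hydrolyses the ester without the ring opening that hydroxide would cause, as in the classical preparation of chromone- and pyranone-2-carboxylic acids.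

Step 11
Reactants: 20 6-(3,4-dihydroxyphenyl)-4-oxo-4H-pyran-2-carboxylic acid
Product: 21 tert-butyldimethylsilyl 6-[3,4-bis(tert-butyldimethylsilyloxy)phenyl]-4-oxo-4H-pyran-2-carboxylate
Conditions: t-BuMe2SiCl, imidazole, DMF, rt
Reagents that add atoms: tert-butyldimethylsilyl chloride, CC(C)(C)[Si](C)(C)Cl
Why: Silylation of both phenols and of the carboxylic acid gives aryl silyl ethers that fluoride removes at the end and a silyl ester that is the direct precursor of the acid chloride.

Step 12
Reactants: 21 tert-butyldimethylsilyl 6-[3,4-bis(tert-butyldimethylsilyloxy)phenyl]-4-oxo-4H-pyran-2-carboxylate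
Product: 23 2-(diazoacetyl)-6-[3,4-bis(tert-butyldimethylsilyloxy)phenyl]-4H-pyran-4-one, via acid chloride 22 (not isolated)
Conditions: (COCl)2, DMF (cat.), CH2Cl2, 0 °C to rt, then evaporation; CH2N2 (excess), Et2O/THF, 0 °C
Reagents that add atoms: diazomethane, C=[N+]=[N-]; oxalyl chloride (chlorine of intermediate 22 only), O=C(Cl)C(=O)Cl
Why: Oxalyl chloride with catalytic DMF converts the silyl ester into the acid chloride without free HCl (the silyl group leaves as its chloride), and acylation of diazomethane (first stage of the Arndt–Eistert sequence) should then give the diazo ketone faster than diazomethane adds to the pyranone double bonds.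

Step 13
Reactants: 23 2-(diazoacetyl)-6-[3,4-bis(tert-butyldimethylsilyloxy)phenyl]-4H-pyran-4-one; 12 siloxyalkyne (1.2 equiv)
Product: 28 2-[3,4-bis(tert-butyldimethylsilyloxy)phenyl]-6-{[(1S,3S)-3-(tert-butyldimethylsilyloxy)-6,6-dimethyl-2-methylidenecyclohexyl]methyl}-5-hydroxy-7-[tri(propan-2-yl)silyloxy]-4H-chromen-4-one, via pyranonyl ketene 24 (not isolated), via cyclobutenone 25 (not isolated), via dienylketene 26 (not isolated), via cyclohexadienone 27 (not isolated)
Conditions: hν (blue LED, 450 nm), ClCH2CH2Cl (degassed), rt; then 80 °C in the dark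
Reagents that add atoms: none
Why: Blue light expels N2 from 23 and the pyranon-2-yl group shifts to the carbene carbon (Wolff rearrangement, which makes C-8–C-8a) to give ketene 24, whose carbonyl carbon is then attacked by the nucleophilic alkyl-bearing carbon of siloxyalkyne 12 in a [2+2] cycloaddition that makes C-5–C-6 and C-7–C-8 and gives cyclobutenone 25. Conrotatory 4π opening of 25 gives dienylketene 26, ring A is closed by a thermal disrotatory 6π electrocyclisation of the ketene carbon onto pyranone C-3 (C-4a–C-5), and dienone 27 enolises at once because its C-4a hydrogen lies between two carbonyl groups, so the ketene oxygen ends as the chelated 5-OH and the siloxy carbon as C-7. The closest known reaction type is the photochemical Wolff and vinylketene benzannulation of aryl and heteroaryl diazomethyl ketones with siloxyalkynes (Danheiser benzannulation), in which the pyranone C-2=C-3 bond here plays the part of the vinyl unit. No stereocentre is formed, since C-4 of 25 and C-4a of 27 are lost on aromatisation and the two stereocentres of 12 are remote from the reacting alkyne. The step needs regioselectivity in the cycloaddition, which the oxygen-polarised alkyne secures (terpenoid CH2 on C-6 and never on C-8), and the ring closure has a single site because pyranone C-2 carries oxygen on its other side. Chemoselectivity rests on the 450 nm light, which is absorbed by the diazo ketone but not by the aryl pyranone, the exocyclic alkene or the silyl ethers, and on the much higher reactivity of the ynol ether towards the ketene compared with the 1,1-disubstituted alkene.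

Step 14
Reactants: 28 silyl-protected target with free 5-OH
Product: 29 2-(3,4-dihydroxyphenyl)-5,7-dihydroxy-6-{[(1S,3S)-3-hydroxy-6,6-dimethyl-2-methylidenecyclohexyl]methyl}-4H-chromen-4-one
Conditions: Bu4NF, AcOH, THF, 0 °C to rt, under argon
Reagents that add atoms: none
Why: Fluoride-mediated desilylation cleaves all four Si–O bonds (one aryl TIPS ether, two aryl TBS ethers, one secondary TBS ether), and the acetic acid buffer keeps the catechol from strong base and the allylic alcohol beside the exocyclic alkene from acid, so that no stereocentre is touched.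

**Compound list**
1 | 4,4-dimethylcyclohex-2-en-1-one | CC1(C)CCC(=O)C=C1 | starting material
2 | 2-iodo-4,4-dimethylcyclohex-2-en-1-one | CC1(C)CCC(=O)C(I)=C1 | intermediate
3 | (1S)-2-iodo-4,4-dimethylcyclohex-2-en-1-ol | IC1=CC(C)(C)CC[C@@H]1O | intermediate
4 | tert-butyl{[(1S)-2-iodo-4,4-dimethylcyclohex-2-en-1-yl]oxy}dimethylsilane | IC1=CC(C)(C)CC[C@@H]1O[Si](C)(C)C(C)(C)C | intermediate
5 | [(6S)-6-(tert-butyldimethylsilyloxy)-3,3-dimethylcyclohex-1-en-1-yl]lithium (vinyllithium, not isolated) | [Li]C1=CC(C)(C)CC[C@@H]1O[Si](C)(C)C(C)(C)C | intermediate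
6 | [(6S)-6-(tert-butyldimethylsilyloxy)-3,3-dimethylcyclohex-1-en-1-yl]methanol | OCC1=CC(C)(C)CC[C@@H]1O[Si](C)(C)C(C)(C)C | intermediate
7 | triethyl orthoacetate | CCOC(C)(OCC)OCC | starting material
8 | 1-ethoxyvinyl ether of 6 (mixed ketene acetal, not isolated) | C=C(OCC)OCC1=CC(C)(C)CC[C@@H]1O[Si](C)(C)C(C)(C)C | intermediate
9 | ethyl 2-[(1S,3S)-3-(tert-butyldimethylsilyloxy)-6,6-dimethyl-2-methylidenecyclohexyl]acetate | C=C1[C@@H](CC(=O)OCC)C(C)(C)CC[C@@H]1O[Si](C)(C)C(C)(C)C | intermediate
10 | lithium enolate of the dibromomethyl ketone from 9 (not isolated) | C=C1[C@@H](CC(O[Li])=C(Br)Br)C(C)(C)CC[C@@H]1O[Si](C)(C)C(C)(C)C | intermediate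
11 | lithium ynolate (not isolated) | C=C1[C@@H](CC#CO[Li])C(C)(C)CC[C@@H]1O[Si](C)(C)C(C)(C)C | intermediate
12 | tert-butyl{[(1S,3S)-4,4-dimethyl-2-methylidene-3-{3-[tri(propan-2-yl)silyloxy]prop-2-yn-1-yl}cyclohexyl]oxy}dimethylsilane (siloxyalkyne) | C=C1[C@@H](CC#CO[Si](C(C)C)(C(C)C)C(C)C)C(C)(C)CC[C@@H]1O[Si](C)(C)C(C)(C)C | intermediate
13 | 3,4-dihydroxyacetophenone | CC(=O)c1ccc(O)c(O)c1 | starting material
14 | 1-[3,4-bis(methoxymethoxy)phenyl]ethan-1-one | CC(=O)c1ccc(OCOC)c(OCOC)c1 | intermediate
15 | ethyl acetate | CCOC(C)=O | starting material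
16 | 1-[3,4-bis(methoxymethoxy)phenyl]butane-1,3-dione | CC(=O)CC(=O)c1ccc(OCOC)c(OCOC)c1 | intermediate
17 | diethyl oxalate | CCOC(=O)C(=O)OCC | starting material
18 | ethyl 6-[3,4-bis(methoxymethoxy)phenyl]-2,4,6-trioxohexanoate | CCOC(=O)C(=O)CC(=O)CC(=O)c1ccc(OCOC)c(OCOC)c1 | intermediate
19 | ethyl 6-(3,4-dihydroxyphenyl)-4-oxo-4H-pyran-2-carboxylate (not isolated) | CCOC(=O)c1cc(=O)cc(-c2ccc(O)c(O)c2)o1 | intermediate
20 | 6-(3,4-dihydroxyphenyl)-4-oxo-4H-pyran-2-carboxylic acid | OC(=O)c1cc(=O)cc(-c2ccc(O)c(O)c2)o1 | intermediate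
21 | tert-butyldimethylsilyl 6-[3,4-bis(tert-butyldimethylsilyloxy)phenyl]-4-oxo-4H-pyran-2-carboxylate | CC(C)(C)[Si](C)(C)OC(=O)c1cc(=O)cc(-c2ccc(O[Si](C)(C)C(C)(C)C)c(O[Si](C)(C)C(C)(C)C)c2)o1 | intermediate
22 | 6-[3,4-bis(tert-butyldimethylsilyloxy)phenyl]-4-oxo-4H-pyran-2-carbonyl chloride (not isolated) | ClC(=O)c1cc(=O)cc(-c2ccc(O[Si](C)(C)C(C)(C)C)c(O[Si](C)(C)C(C)(C)C)c2)o1 | intermediate
23 | 2-(diazoacetyl)-6-[3,4-bis(tert-butyldimethylsilyloxy)phenyl]-4H-pyran-4-one | [N-]=[N+]=CC(=O)c1cc(=O)cc(-c2ccc(O[Si](C)(C)C(C)(C)C)c(O[Si](C)(C)C(C)(C)C)c2)o1 | intermediate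
24 | {6-[3,4-bis(tert-butyldimethylsilyloxy)phenyl]-4-oxo-4H-pyran-2-yl}ketene (not isolated) | O=C=Cc1cc(=O)cc(-c2ccc(O[Si](C)(C)C(C)(C)C)c(O[Si](C)(C)C(C)(C)C)c2)o1 | intermediate
25 | 2-(terpenoid methyl)-3-(triisopropylsilyloxy)-4-(pyranon-2-yl)cyclobut-2-en-1-one, ring C-4 unassigned (not isolated) | C=C1[C@@H](CC2=C(O[Si](C(C)C)(C(C)C)C(C)C)C(c3cc(=O)cc(-c4ccc(O[Si](C)(C)C(C)(C)C)c(O[Si](C)(C)C(C)(C)C)c4)o3)C2=O)C(C)(C)CC[C@@H]1O[Si](C)(C)C(C)(C)C | intermediate
26 | dienylketene with ketene and pyranonyl groups cis on the siloxy alkene (not isolated) | C=C1[C@@H](CC(=C=O)/C(O[Si](C(C)C)(C(C)C)C(C)C)=C\c2cc(=O)cc(-c3ccc(O[Si](C)(C)C(C)(C)C)c(O[Si](C)(C)C(C)(C)C)c3)o2)C(C)(C)CC[C@@H]1O[Si](C)(C)C(C)(C)C | intermediate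
27 | 4aH-chromene-4,5-dione (cyclohexadienone before enolisation), C-4a unassigned (not isolated) | C=C1[C@@H](CC2=C(O[Si](C(C)C)(C(C)C)C(C)C)C=C3OC(c4ccc(O[Si](C)(C)C(C)(C)C)c(O[Si](C)(C)C(C)(C)C)c4)=CC(=O)C3C2=O)C(C)(C)CC[C@@H]1O[Si](C)(C)C(C)(C)C | intermediate
28 | 2-[3,4-bis(tert-butyldimethylsilyloxy)phenyl]-6-{[(1S,3S)-3-(tert-butyldimethylsilyloxy)-6,6-dimethyl-2-methylidenecyclohexyl]methyl}-5-hydroxy-7-[tri(propan-2-yl)silyloxy]-4H-chromen-4-one | C=C1[C@@H](Cc2c(O[Si](C(C)C)(C(C)C)C(C)C)cc3oc(-c4ccc(O[Si](C)(C)C(C)(C)C)c(O[Si](C)(C)C(C)(C)C)c4)cc(=O)c3c2O)C(C)(C)CC[C@@H]1O[Si](C)(C)C(C)(C)C | intermediate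
29 | 2-(3,4-dihydroxyphenyl)-5,7-dihydroxy-6-{[(1S,3S)-3-hydroxy-6,6-dimethyl-2-methylidenecyclohexyl]methyl}-4H-chromen-4-one | C=C1[C@@H](Cc2c(O)cc3oc(-c4ccc(O)c(O)c4)cc(=O)c3c2O)C(C)(C)CC[C@@H]1O | target

**Step count**
Total step count: 14 (steps 1–6 alkyne arm, steps 7–12 diazo ketone arm, steps 13–14 endgame). Longest linear sequence: 8 steps (1–6, 13, 14; the diazo ketone arm 7–12, 13, 14 is equally long).

**Steps most likely to fail**

Step 13 (benzannulation). Nitrogen may be lost without a clean Wolff shift (carbene chemistry sensitised by the aryl pyranone), the ketene may dimerise before it meets the alkyne, or conversion may stall because the growing flavone screens the light. The fallback makes the same ketene without light. It sets out from diazo ketone 23. Treatment with PhCO2Ag and Et3N in THF/H2O in the dark (Arndt–Eistert homologation) should give {6-[3,4-bis(tert-butyldimethylsilyloxy)phenyl]-4-oxo-4H-pyran-2-yl}acetic acid F1. (COCl)2 with catalytic DMF in CH2Cl2 at 0 °C should give the corresponding acetyl chloride F2. Slow addition of Et3N to F2 and alkyne 12 in toluene at 80 °C should dehydrochlorinate F2 to ketene 24, which is taken up by 12 as it forms and passes through 25, 26 and 27; the route is rejoined at 28.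

Step 5 (Johnson–Claisen). The facial selectivity of the [3,3] shift relative to the silyloxy group may be poor, or bond formation beside the quaternary carbon may be slow enough for the silyl ether to suffer.

Step 6 (Kowalski homologation). The carbenoid rearrangement may be incomplete on the β-branched ester, or the ynolate may be silylated on carbon and the ynol ether lost by hydrolysis on isolation. The fallback makes the ynolate by oxidation of an acetylide and sets out from ester 9. Reduction with i-Bu2AlH in CH2Cl2 at −78 °C should give 2-[(1S,3S)-3-(tert-butyldimethylsilyloxy)-6,6-dimethyl-2-methylidenecyclohexyl]acetaldehyde F3. Ohira–Bestmann alkynylation (dimethyl (1-diazo-2-oxopropyl)phosphonate, K2CO3, MeOH) should give the terminal alkyne tert-butyl{[(1S,3S)-4,4-dimethyl-2-methylidene-3-(prop-2-yn-1-yl)cyclohexyl]oxy}dimethylsilane F4. Deprotonation with n-BuLi and oxidation of the lithium acetylide with t-BuOOLi in THF (−78 to 0 °C) should give lithium ynolate 11, where the route is rejoined; silylation as in step 6 gives 12.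

**Further compounds**
F1 | step 13 | {6-[3,4-bis(tert-butyldimethylsilyloxy)phenyl]-4-oxo-4H-pyran-2-yl}acetic acid | OC(=O)Cc1cc(=O)cc(-c2ccc(O[Si](C)(C)C(C)(C)C)c(O[Si](C)(C)C(C)(C)C)c2)o1
F2 | step 13 | {6-[3,4-bis(tert-butyldimethylsilyloxy)phenyl]-4-oxo-4H-pyran-2-yl}acetyl chloride | ClC(=O)Cc1cc(=O)cc(-c2ccc(O[Si](C)(C)C(C)(C)C)c(O[Si](C)(C)C(C)(C)C)c2)o1
F3 | step 6 | 2-[(1S,3S)-3-(tert-butyldimethylsilyloxy)-6,6-dimethyl-2-methylidenecyclohexyl]acetaldehyde | C=C1[C@@H](CC=O)C(C)(C)CC[C@@H]1O[Si](C)(C)C(C)(C)C
F4 | step 6 | tert-butyl{[(1S,3S)-4,4-dimethyl-2-methylidene-3-(prop-2-yn-1-yl)cyclohexyl]oxy}dimethylsilane | C=C1[C@@H](CC#C)C(C)(C)CC[C@@H]1O[Si](C)(C)C(C)(C)C
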